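The numbers in the tables were generated by integration from invented constants; scatter was added.

Slowness was what I saw first. The midnight flask made 37 % product in 15.0 h, but only 13 percentage points more between 72.0 h and 192 h, although 28.0 % of the charge had not become product at the earlier time.

common to all: starting material 0.10 M; free enzyme 0.033 mol%; impurity 14 µM

| charge | temperature | remark | time |
|---|---|---|---|
| midnight | 5 °C | the very flask that is asked about, followed so far |  |
| noon | −10 °C | run made earlier |  |
| flask | 5 °C |  | 8.0 d |

| run | time / h | product / % |
|---|---|---|
| midnight | 15.0 | 37 |
| midnight | 40.0 | 65 |
| midnight | 72.0 | 72 |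
| midnight | 192 | 85 |
| noon | 30.0 | 32 |
| noon | 96.0 | 64 |
| noon | 144 | 73 |
| noon | 360 | 88 |

(readings scatter by 2 percentage points)

- elm: at 8.0 d add free enzyme, 100 % of the amount charged, then wait 15 d
- ash: change nothing and wait 15 d more
- larch: at 8.0 d take out 90 % of the product then present, then wait 15 d
- alder: at 8.0 d raise the temperature by 25 K, then wait 15 d

- removed product is counted in
- additions bring no volume worth counting

1. product, in percent of the starting material first charged, at 8.0 d
2. the remedy with the largest gain of product, or "none" below 2 percentage points (elm / ash / larch / alder / none)
3. product present, with what was taken out counted in, in percent of the starting material first charged, after larch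
4. product present, with what was taken out counted in, in percent of the starting material first charged, after alder

A rate that fades like this asks where the enzyme went, so I kept a ledger of the catalyst in the midnight flask. First entry: the charge, [free enzyme] = 33.0 µM. Second entry: I assumed that impurity takes enzyme mole for mole. Impurity is then the limiting reagent of that loss, since [impurity] = 14 µM stood below the enzyme charge. Both runs carried the same amount, so they showed no effect of changing it. Third entry: my working charge, the enzyme charge minus the impurity, 19.0 µM. Last entry: the readings kept slowing, so I wrote off a further part of the working charge to fading, amount open.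

The reading of 85 % at 192 h was my answer for the asked time. For the remedies I reasoned that elm adds 33.0 µM, which is 1.74 times the working charge, provided the impurity had gone by then. Ash, larch and alder add no enzyme, so I put elm first.

The forecast gave 84.5 % at the asked time, elm as best, 85.5 % after larch and 85.2 % after alder, on the ground “Enzyme dying fits both runs”.

The flask gave 84.8 %. The largest gain came from elm, 9.5 points, against 4.1 points for ash, 4.1 points for larch and 0.025 points for alder. Larch ended at 88.9 %, alder at 84.8 %.

    free enzyme → unfolded enzyme (k = 8.10 × 10⁻⁵ /min, Ea = 204 kJ/mol)
    starting material + free enzyme → product + free enzyme, rate k2*[starting material]^2.5*[free enzyme]/(1 + ([starting material]/Kh2)^2.5) (0.0650 M, k = 2900 /M².5/min, Ea = 38.0 kJ/mol)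
    free enzyme + impurity → spent catalyst (k = 510 /M/min, Ea = 50.0 kJ/mol)
    (constants at 5 °C)

At 192 h the flask held free enzyme at 22.5 %, unfolded enzyme at 35.0 % and spent catalyst at 42.4 %, with impurity at 0 %. Free plus unfolded enzyme came to 57.5 % of the enzyme charge, and the working charge of 19.0 µM was 57.6 % of that charge. In the neighbouring flask with [impurity] = 56.0 µM, the same subtraction gave −23.0 µM, a negative working charge, with 41.1 % of the impurity over. That flask held free enzyme at 0 %, impurity at 41.3 % of its charge, and product at 3.98 % after 192 h.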